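Numbering used throughout: ring A is numbered as a 2-hydroxy-6-methylbenzoate (C1 methoxycarbonyl, C2 hydroxyl, C4 the ester oxygen, C6 methyl). Ring B is numbered from its carboxyl carbon (C1; C2 and C5 methyl, C3 chlorine, C4 and C6 oxygen). All names keep this numbering.

## The problem

Compound 18 is a depside: the C4 oxygen of a methyl 2-hydroxy-6-methylbenzoate (ring A) is acylated by 3-chloro-4,6-dihydroxy-2,5-dimethylbenzoic acid (ring B). It has no stereocentre, so the task is one of regiochemistry and chemoselectivity. Ring B is hexasubstituted and its carboxyl carbon lies between a methyl group and an oxygen, so acyl transfer from it through a tetrahedral intermediate is slow. The only skeletal bond to be made is the ester link between the rings, and it can be closed from either side: acyl carbon to oxygen, or ring A C4 to oxygen. The finished molecule tolerates little: hydroxide, alkoxide and fluoride cleave or transesterify the aryl ester and the methyl ester, hydrogenolysis endangers the aryl chloride, and three free phenols leave both rings open to electrophiles and oxidants. Protecting groups must therefore leave under non-basic, non-reductive conditions. The feature that makes the key step possible is ring A C4: it is para to the methoxycarbonyl group, so an aryl group bound through C4 to trivalent iodine is the electrophilic partner, and in a 2-alkoxy-6-methylbenzoate C4–H is the only ring hydrogen without an ortho neighbour, so it can be reached by sterically governed C–H borylation. Ring B complements this: all of its ring positions are occupied, so its carboxylate can serve as a plain oxygen nucleophile without competing ring chemistry.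

## Retrosynthesis

**18 from 17.** The last cut removes three O–alkyl bonds: the two benzyl ethers on ring B and the isopropyl ether at ring A C2. Hydrogenolysis is excluded by the C3 chlorine, and basic or fluoride deprotection by the aryl ester, so all three groups are chosen to leave by Lewis-acid dealkylation in one operation. Precursor 17 has the full skeleton but no free phenol. The forward step must cleave the ethers at or below 0 °C and leave the chlorine and both esters alone.

**17 from 6 and 14.** The ester link is cut at the ring A C4–O bond, not at the acyl C–O bond. The acyl cut would ask a di-ortho-substituted benzoyl derivative to accept a phenol at its shielded carbonyl carbon. The aryl cut makes acid 6 a nucleophile through its unhindered oxygen and puts the electrophilic role on ring A, as diaryliodonium salt 14. This divides the target into two benzenoid halves of similar size. The forward step must transfer the ring A aryl group, and not the auxiliary aryl group, from iodine to oxygen.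

**14 from 11 and 12.** The iodine–auxiliary bond is cut, giving aryl iodide 11 and arene 12. In the forward direction 11 is oxidised at iodine to 13, which substitutes 12. Arene 12 is chosen because its three ring positions are equivalent, so only one salt can form, and because the resulting aryl group is electron-rich and flanked by two methoxy groups and so stays on iodine in the key step.

**11 from 10 from 9.** The C4–I bond is traced back to a C4–B bond and that to the C4–H bond of 9. Electrophilic halogenation of 8 or 9 would go ortho and para to the oxygen, at C3 and C5, so it cannot reach C4; a sterically controlled C–H borylation can. This step dictates the protecting group on ring A. A benzyl ether would offer the catalyst the unhindered meta and para C–H bonds of its own phenyl ring. An isopropyl ether has no aromatic C–H bond, adds bulk beside C3, and leaves with the same Lewis acid that removes the benzyl ethers.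

**9 from 8 from 7.** Two O–C bonds are cut, the ether first and then the methyl ester, leading to the commercial acid 7. The forward order is esterification on the carboxylate, then alkylation of the chelated phenol.

**6 from 5, 4, 3 and 1.** Ring B needs only functional-group changes on the commercial resorcinol 1, whose two methyl groups and two oxygens are already correctly placed. The acid is traced to aldehyde 5; this avoids saponifying a hindered ester after benzylation. The benzyl ethers are then cut to give 4, the C3–Cl bond to give 3, and the formyl C–C bond to give 1. Formylation precedes chlorination in the forward sense, so that the chlorination finds a single free ring position.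

## Roads not taken

**Alternative 1:** The cut passes through ring A. Bonds C1–C6 and C3–C4 are broken, leading to methyl acetoacetate (A1) and methyl crotonate (A2). In the forward direction, alkoxide-mediated Michael addition and Claisen condensation would close ring A as methyl 6-methyl-2,4-dioxocyclohexane-1-carboxylate (A3, racemic trans; both centres disappear on aromatisation). Its C4 enol oxygen would be acylated with an activated form of acid 6 to give enol ester A4, and ring A would be dehydrogenated last.
- Merits: A1 and A2 are bulk chemicals. Ring A arrives in one step with ester, methyl group and both oxygens in place, four steps shorter than the path from 7 to 14. No precious metal or hypervalent iodine is needed.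
- Weak points: A3 is an ambident vinylogous acid. O-Acylation must choose the C4 oxygen over the C2 oxygen and over carbon C3. The ester bond is still made by acyl transfer from the di-ortho-substituted ring B carbonyl, now onto a weaker nucleophile. A4 is a vinylogous anhydride, prone to acyl migration and cleavage. The late oxidation must aromatise ring A without halogenating C3 or C5 and without touching the benzyl ethers.
- Comparison: this road is shorter and cheaper for ring A. The chosen plan sets against it a ring A that is aromatic from the start and a coupling in which only the carboxylate oxygen of ring B has to react, so the main risk does not fall on the last two steps.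

**Alternative 2:** Ring B is built, not bought. Bonds C1–C2, C3–C4, C4–C5 and C6–C1 are cut, leading to the ring A ester of (E)-5-chloro-2-diazo-4-methyl-3-oxopent-4-enoic acid (A5) and 1-(triisopropylsiloxy)propyne (A6). On irradiation A5 would undergo Wolff rearrangement to an ester-substituted vinylketene. Cycloaddition with A6, four-electron ring opening, six-electron ring closure and tautomerisation would give A7, the target with the ring B C6 hydroxyl as its triisopropylsilyl ether; desilylation would finish the synthesis.
- Merits: the ester link is made early from an unhindered malonate-type acyl unit, so the hindered-acid problem does not arise. The substitution pattern of ring B follows from the connectivity of the two components. Only one protecting group is carried, and the key step itself installs it.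
- Weak points: 2-diazo-1,3-dicarbonyl compounds are reluctant Wolff substrates, and the ester-stabilised ketene is a poor partner for the ynol ether. The chlorovinyl ketone of A5 is a Michael acceptor and is hard to carry through diazo transfer. The salicylate chromophore of ring A absorbs in the same region as the diazo group. A6 is moisture-sensitive. The final fluoride treatment is basic towards the depside.
- Comparison: this road is the more convergent in idea, and it is better in that no hindered acid is ever esterified and only one silyl ether is removed at the end. The chosen plan sets against it that the pattern of ring B is already present in 1 and is completed by four routine steps, and that each of its steps belongs to a widely used reaction class.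

**Alternative 3:** Ring A bonds C1–C2 and C5–C6 are cut, leading to diene A8 (the 4-methoxy-4-(trimethylsilyloxy)buta-1,3-dien-2-yl ester of the bis(methoxymethyl)-protected ring B acid) and methyl but-2-ynoate (A9). Cycloaddition followed by acidic work-up, which removes methanol and the silyl group, would give A10, the target with both ring B phenols as methoxymethyl ethers.
- Merits: ring A appears regiospecifically with its C2 hydroxyl free and the ester and methyl group in place. The oxygen joining the rings is never a free phenol. The step count is the lowest of all four plans.
- Weak points: the enol ester of A8 must itself be made by O-acylation of an acetoacetate enolate with the hindered ring B acyl electrophile, the very acyl transfer the chosen plan avoids, and C-acylation competes. The silyl ketene acetal must be formed by deprotonation next to an aryl ester. The acyloxy group makes the diene less electron-rich than the dialkoxy dienes known to perform well, and A9 is a sluggish, β-substituted dienophile. The methoxymethyl ethers need a separate protic acid step.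
- Comparison: this road is the shortest on paper. The chosen plan needs five steps to reach 14, but none of them depends on acyl transfer from the hindered acid or on an untested diene.

Key step: step 10

## Route

Step 1
Reactants: 1 2,5-dimethylbenzene-1,3-diol (2,5-dimethylresorcinol)
Product: 3 4,6-dihydroxy-2,5-dimethylbenzaldehyde, via iminium chloride 2 (not isolated)
Conditions: POCl3, DMF, MeCN, 0 °C to rt; then H2O, 50 °C
Reagents that add atoms: N,N-dimethylformamide CN(C)C=O; water O
Why: Vilsmeier–Haack formylation; the two free ring positions of 1 are equivalent by symmetry and each is ortho to one hydroxyl and para to the other, the iminium group of 2 deactivates the ring against a second substitution, and hydrolysis of 2 should deliver the aldehyde with its oxygen taken from water.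

Step 2
Reactants: 3 4,6-dihydroxy-2,5-dimethylbenzaldehyde
Product: 4 3-chloro-4,6-dihydroxy-2,5-dimethylbenzaldehyde
Conditions: SO2Cl2, Et2O, 0 °C to rt
Reagents that add atoms: sulfuryl chloride O=S(=O)(Cl)Cl
Why: Electrophilic aromatic chlorination; only C3 is still unsubstituted and it is ortho to the C4 hydroxyl and para to the C6 hydroxyl, so the site is fixed by the substrate and one equivalent of reagent should suffice.

Step 3
Reactants: 4 3-chloro-4,6-dihydroxy-2,5-dimethylbenzaldehyde
Product: 5 4,6-bis(benzyloxy)-3-chloro-2,5-dimethylbenzaldehyde
Conditions: BnBr, K2CO3, DMF, 60 °C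
Reagents that add atoms: benzyl bromide BrCc1ccccc1
Why: Williamson ether synthesis; both phenoxides should be alkylated by the reactive benzylic bromide in DMF, the chelated C6 hydroxyl needing the raised temperature.

Step 4
Reactants: 5 4,6-bis(benzyloxy)-3-chloro-2,5-dimethylbenzaldehyde
Product: 6 4,6-bis(benzyloxy)-3-chloro-2,5-dimethylbenzoic acid
Conditions: NaClO2, NaH2PO4, 2-methyl-2-butene, tBuOH/THF/H2O, rt
Reagents that add atoms: sodium chlorite [Na+].[O-]Cl=O
Why: Pinnick oxidation; chlorous acid adds to the aldehyde and fragments to the acid, the alkene takes up the hypochlorous acid, and the fully substituted ring offers no position for chlorination while benzyl ethers and aryl chloride are inert.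

Step 5
Reactants: 7 2-hydroxy-6-methylbenzoic acid (6-methylsalicylic acid)
Product: 8 methyl 2-hydroxy-6-methylbenzoate
Conditions: MeI, KHCO3, DMF, rt
Reagents that add atoms: iodomethane CI
Why: Carboxylate alkylation (SN2); hydrogencarbonate deprotonates only the carboxylic acid and leaves the chelated phenol protonated, and the method avoids the slow Fischer esterification of a di-ortho-substituted acid.

Step 6
Reactants: 8 methyl 2-hydroxy-6-methylbenzoate
Product: 9 methyl 2-isopropoxy-6-methylbenzoate
Conditions: 2-bromopropane, K2CO3, DMF, 60 °C
Reagents that add atoms: 2-bromopropane CC(C)Br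
Why: Williamson ether synthesis with a secondary bromide; an excess of the halide makes up for some elimination, and the hindered methyl ester is not touched by carbonate.

Step 7
Reactants: 9 methyl 2-isopropoxy-6-methylbenzoate
Product: 10 methyl 2-isopropoxy-6-methyl-4-(4,4,5,5-tetramethyl-1,3,2-dioxaborolan-2-yl)benzoate
Conditions: B2pin2, [Ir(OMe)(cod)]2 (cat.), 4,4'-di-tert-butyl-2,2'-bipyridine (cat.), THF, 80 °C
Reagents that add atoms: bis(pinacolato)diboron CC1(C)OB(B2OC(C)(C)C(C)(C)O2)OC1(C)C
Why: Iridium-catalysed, sterically controlled aromatic C–H borylation; C4–H is the only ring hydrogen without an ortho substituent (C3–H lies beside the isopropoxy group, C5–H beside the methyl group), and the isopropyl ether offers no competing aromatic C–H bond.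

Step 8
Reactants: 10 methyl 2-isopropoxy-6-methyl-4-(4,4,5,5-tetramethyl-1,3,2-dioxaborolan-2-yl)benzoate
Product: 11 methyl 4-iodo-2-isopropoxy-6-methylbenzoate
Conditions: CuI (cat.), 1,10-phenanthroline (cat.), KI, MeOH/H2O, air, 80 °C
Reagents that add atoms: potassium iodide [K+].[I-]
Why: Copper-mediated iododeboronation; the aryl group passes from boron to copper, air oxidises the copper centre and C–I bond formation follows at the carbon that carried boron, so the regiochemistry of step 7 is kept.

Step 9
Reactants: 11 methyl 4-iodo-2-isopropoxy-6-methylbenzoate; 12 1,3,5-trimethoxybenzene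
Product: 14 [3-isopropoxy-4-(methoxycarbonyl)-5-methylphenyl](2,4,6-trimethoxyphenyl)iodonium tosylate, via hydroxy(tosyloxy)iodane 13 (not isolated)
Conditions: mCPBA, TsOH·H2O, MeCN, 77 °C; then 12, 77 °C; precipitation with Et2O
Reagents that add atoms: p-toluenesulfonic acid monohydrate Cc1ccc(S(=O)(=O)O)cc1.O
Why: One-pot oxidation of the aryl iodide to trivalent iodine (13) followed by electrophilic aromatic substitution of 12 at iodine; 12 is far more nucleophilic than the ester-bearing ring of 11, its three ring positions are equivalent, and ester and isopropyl ether should tolerate the sulfonic acid.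

Step 10
Reactants: 6 4,6-bis(benzyloxy)-3-chloro-2,5-dimethylbenzoic acid; 14 [3-isopropoxy-4-(methoxycarbonyl)-5-methylphenyl](2,4,6-trimethoxyphenyl)iodonium tosylate
Product: 17 methyl 4-{[4,6-bis(benzyloxy)-3-chloro-2,5-dimethylbenzoyl]oxy}-2-isopropoxy-6-methylbenzoate, via potassium carboxylate 15 (not isolated), via diaryliodanyl carboxylate 16 (not isolated)
Conditions: KOtBu, toluene, rt; then 14, 110 °C
Reagents that add atoms: none
Why: KOtBu converts 6 into carboxylate 15, which displaces tosylate at the trivalent iodine of 14 to give the T-shaped diaryl-λ3-iodanyl carboxylate 16. Ligand coupling at iodine then joins the carboxylate oxygen to the ipso carbon of the ring A aryl group, forming the ring A C4–O bond and releasing monovalent iodine as 2-iodo-1,3,5-trimethoxybenzene. The closest known reaction type is the metal-free O-arylation of carboxylic acids with diaryliodonium salts in hot toluene, which accepts di-ortho-substituted benzoic acids because the acid reacts through oxygen and its shielded carbonyl carbon is never attacked. No ring is closed and no stereocentre is formed. The selectivity needed is transfer of the ring A aryl group and not of the auxiliary: the ipso carbon of the trimethoxyphenyl group is electron-rich and flanked by two methoxy groups, whereas the ring A ipso carbon has no ortho substituent and is para to the methoxycarbonyl group, which stabilises the charge that builds up there during coupling. A preformed carboxylate with no excess base should keep aryne formation and ester cleavage out, and the benzyl and isopropyl ethers, the aryl chloride and the methyl ester do not react with the salt.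

Step 11
Reactants: 17 methyl 4-{[4,6-bis(benzyloxy)-3-chloro-2,5-dimethylbenzoyl]oxy}-2-isopropoxy-6-methylbenzoate
Product: 18 methyl 4-[(3-chloro-4,6-dihydroxy-2,5-dimethylbenzoyl)oxy]-2-hydroxy-6-methylbenzoate
Conditions: BCl3, pentamethylbenzene, CH2Cl2, −78 °C to 0 °C; then MeOH, H2O
Reagents that add atoms: none
Why: Lewis-acid ether cleavage; BCl3 should remove the benzyl groups at low temperature as cations that pentamethylbenzene traps by Friedel–Crafts alkylation, and on warming to 0 °C it should cleave the isopropyl ether, helped by chelation to the neighbouring ester carbonyl, while aryl chloride, methyl ester and aryl ester stay intact.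

## Compound list

1 | 2,5-dimethylbenzene-1,3-diol (2,5-dimethylresorcinol) | Cc1cc(O)c(C)c(O)c1 | starting material
2 | N-[(4,6-dihydroxy-2,5-dimethylphenyl)methylidene]-N-methylmethanaminium chloride | C[N+](C)=Cc1c(C)cc(O)c(C)c1O.[Cl-] | intermediate (not isolated)
3 | 4,6-dihydroxy-2,5-dimethylbenzaldehyde | O=Cc1c(C)cc(O)c(C)c1O | intermediate
4 | 3-chloro-4,6-dihydroxy-2,5-dimethylbenzaldehyde | O=Cc1c(C)c(Cl)c(O)c(C)c1O | intermediate
5 | 4,6-bis(benzyloxy)-3-chloro-2,5-dimethylbenzaldehyde | O=Cc1c(C)c(Cl)c(OCc2ccccc2)c(C)c1OCc1ccccc1 | intermediate
6 | 4,6-bis(benzyloxy)-3-chloro-2,5-dimethylbenzoic acid | O=C(O)c1c(C)c(Cl)c(OCc2ccccc2)c(C)c1OCc1ccccc1 | intermediate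
7 | 2-hydroxy-6-methylbenzoic acid (6-methylsalicylic acid) | Cc1cccc(O)c1C(=O)O | starting material
8 | methyl 2-hydroxy-6-methylbenzoate | COC(=O)c1c(C)cccc1O | intermediate
9 | methyl 2-isopropoxy-6-methylbenzoate | COC(=O)c1c(C)cccc1OC(C)C | intermediate
10 | methyl 2-isopropoxy-6-methyl-4-(4,4,5,5-tetramethyl-1,3,2-dioxaborolan-2-yl)benzoate | COC(=O)c1c(C)cc(B2OC(C)(C)C(C)(C)O2)cc1OC(C)C | intermediate
11 | methyl 4-iodo-2-isopropoxy-6-methylbenzoate | COC(=O)c1c(C)cc(I)cc1OC(C)C | intermediate
12 | 1,3,5-trimethoxybenzene | COc1cc(OC)cc(OC)c1 | starting material
13 | methyl 4-[hydroxy(tosyloxy)-λ3-iodanyl]-2-isopropoxy-6-methylbenzoate | COC(=O)c1c(C)cc(I(O)OS(=O)(=O)c2ccc(C)cc2)cc1OC(C)C | intermediate (not isolated)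
14 | [3-isopropoxy-4-(methoxycarbonyl)-5-methylphenyl](2,4,6-trimethoxyphenyl)iodonium tosylate | COC(=O)c1c(C)cc([I+]c2c(OC)cc(OC)cc2OC)cc1OC(C)C.Cc1ccc(S(=O)(=O)[O-])cc1 | intermediate
15 | potassium 4,6-bis(benzyloxy)-3-chloro-2,5-dimethylbenzoate | [K+].[O-]C(=O)c1c(C)c(Cl)c(OCc2ccccc2)c(C)c1OCc1ccccc1 | intermediate (not isolated)
16 | [3-isopropoxy-4-(methoxycarbonyl)-5-methylphenyl](2,4,6-trimethoxyphenyl)-λ3-iodanyl 4,6-bis(benzyloxy)-3-chloro-2,5-dimethylbenzoate | COC(=O)c1c(C)cc(I(OC(=O)c2c(C)c(Cl)c(OCc3ccccc3)c(C)c2OCc2ccccc2)c2c(OC)cc(OC)cc2OC)cc1OC(C)C | intermediate (not isolated)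
17 | methyl 4-{[4,6-bis(benzyloxy)-3-chloro-2,5-dimethylbenzoyl]oxy}-2-isopropoxy-6-methylbenzoate | COC(=O)c1c(C)cc(OC(=O)c2c(C)c(Cl)c(OCc3ccccc3)c(C)c2OCc2ccccc2)cc1OC(C)C | intermediate
18 | methyl 4-[(3-chloro-4,6-dihydroxy-2,5-dimethylbenzoyl)oxy]-2-hydroxy-6-methylbenzoate | COC(=O)c1c(C)cc(OC(=O)c2c(C)c(Cl)c(O)c(C)c2O)cc1O | target

## Step count and risks

Total step count: 11 (steps 1–4 for ring B, steps 5–9 for the ring A iodonium salt, steps 10 and 11 for coupling and deprotection).
Longest linear sequence: 7 steps (7 → 8 → 9 → 10 → 11 → 14 → 17 → 18).

**Step 10 (key step).** The likeliest failure is breakdown of iodane 16 before ligand coupling, by homolysis or by transfer of the auxiliary aryl group. This would be favoured if the tosylate salt dissolves poorly in toluene and ligand exchange with the bulky carboxylate is slow. The fallback gives up the arylation and forms the same ester bond from the acyl side. It sets out from 10 and 6 and comes back at 17. Oxidation of 10 with H2O2 and aqueous NaOH in THF at 0 °C should give methyl 4-hydroxy-2-isopropoxy-6-methylbenzoate F1. Acid 6 and F1 are then combined with trifluoroacetic anhydride in toluene at room temperature. The mixed anhydride 4,6-bis(benzyloxy)-3-chloro-2,5-dimethylbenzoic trifluoroacetic anhydride F2 should ionise to an acylium ion, which di-ortho substitution favours, and this is captured by the phenol to give 17.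

**Step 9.** The peracid may oxidise the alkoxy- and methyl-substituted ring instead of iodine, intermediate 13 may attack a second molecule of its own arene before 12 is added, and the salt may separate as an oil instead of a solid. The fallback avoids trivalent iodine altogether. It sets out from 10 and 6 and comes back at 17. Cleavage of the pinacol ester of 10 with NaIO4 and NH4OAc in aqueous acetone should give [3-isopropoxy-4-(methoxycarbonyl)-5-methylphenyl]boronic acid F3. F3 is then coupled with acid 6 under Chan–Lam conditions (Cu(OTf)2, urea, EtOAc, 60 °C, air), in which the carboxylate is arylated on a copper centre and the ring A C4–O bond is again the one formed.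

**Step 11.** The isopropyl ether may cleave incompletely at the temperature the two esters tolerate. Forcing the reaction risks Lewis-acid cleavage of the hindered methyl ester and C-benzylation of ring A by benzyl cations that escape the scavenger. The fallback moves the isopropyl cleavage to an early, robust intermediate and carries benzyl on ring A from there on. It sets out from 11 and comes back at 18.
- BCl3 in CH2Cl2 at 0 °C to room temperature should give methyl 2-hydroxy-4-iodo-6-methylbenzoate F4.
- BnBr and K2CO3 in DMF should give methyl 2-(benzyloxy)-4-iodo-6-methylbenzoate F5. The benzyl group is introduced after the borylation, so it cannot interfere there.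
- Oxidation with mCPBA and TsOH·H2O, passing through methyl 2-(benzyloxy)-4-[hydroxy(tosyloxy)-λ3-iodanyl]-6-methylbenzoate F6, and condensation with 12 should give [3-(benzyloxy)-4-(methoxycarbonyl)-5-methylphenyl](2,4,6-trimethoxyphenyl)iodonium tosylate F7.
- Arylation of carboxylate 15, made from 6 as in step 10, should pass through [3-(benzyloxy)-4-(methoxycarbonyl)-5-methylphenyl](2,4,6-trimethoxyphenyl)-λ3-iodanyl 4,6-bis(benzyloxy)-3-chloro-2,5-dimethylbenzoate F8 and give methyl 2-(benzyloxy)-4-{[4,6-bis(benzyloxy)-3-chloro-2,5-dimethylbenzoyl]oxy}-6-methylbenzoate F9.
- BCl3 and pentamethylbenzene at −78 °C should then remove all three benzyl groups and give 18 without warming.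

**Step 2.** Ipso attack at the formyl-bearing carbon with loss of the aldehyde, or radical chlorination of a ring methyl group, may compete with substitution at C3. The fallback reverses the order of the two substitutions. It sets out from 1 and comes back at 4. Monochlorination of 1 with N-chlorosuccinimide in MeCN at 0 °C should give 4-chloro-2,5-dimethylbenzene-1,3-diol F10. Its single remaining ring position is then formylated under the conditions of step 1, through N-[(3-chloro-4,6-dihydroxy-2,5-dimethylphenyl)methylidene]-N-methylmethanaminium chloride F11, to give 4. The price is a risk of dichlorination in the first operation, which is why the main route formylates first.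

## Further compounds

F1 | step 10 | methyl 4-hydroxy-2-isopropoxy-6-methylbenzoate | COC(=O)c1c(C)cc(O)cc1OC(C)C
F2 | step 10 | 4,6-bis(benzyloxy)-3-chloro-2,5-dimethylbenzoic trifluoroacetic anhydride | O=C(OC(=O)C(F)(F)F)c1c(C)c(Cl)c(OCc2ccccc2)c(C)c1OCc1ccccc1
F3 | step 9 | [3-isopropoxy-4-(methoxycarbonyl)-5-methylphenyl]boronic acid | COC(=O)c1c(C)cc(B(O)O)cc1OC(C)C
F4 | step 11 | methyl 2-hydroxy-4-iodo-6-methylbenzoate | COC(=O)c1c(C)cc(I)cc1O
F5 | step 11 | methyl 2-(benzyloxy)-4-iodo-6-methylbenzoate | COC(=O)c1c(C)cc(I)cc1OCc1ccccc1
F6 | step 11 | methyl 2-(benzyloxy)-4-[hydroxy(tosyloxy)-λ3-iodanyl]-6-methylbenzoate | COC(=O)c1c(C)cc(I(O)OS(=O)(=O)c2ccc(C)cc2)cc1OCc1ccccc1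
F7 | step 11 | [3-(benzyloxy)-4-(methoxycarbonyl)-5-methylphenyl](2,4,6-trimethoxyphenyl)iodonium tosylate | COC(=O)c1c(C)cc([I+]c2c(OC)cc(OC)cc2OC)cc1OCc1ccccc1.Cc1ccc(S(=O)(=O)[O-])cc1
F8 | step 11 | [3-(benzyloxy)-4-(methoxycarbonyl)-5-methylphenyl](2,4,6-trimethoxyphenyl)-λ3-iodanyl 4,6-bis(benzyloxy)-3-chloro-2,5-dimethylbenzoate | COC(=O)c1c(C)cc(I(OC(=O)c2c(C)c(Cl)c(OCc3ccccc3)c(C)c2OCc2ccccc2)c2c(OC)cc(OC)cc2OC)cc1OCc1ccccc1
F9 | step 11 | methyl 2-(benzyloxy)-4-{[4,6-bis(benzyloxy)-3-chloro-2,5-dimethylbenzoyl]oxy}-6-methylbenzoate | COC(=O)c1c(C)cc(OC(=O)c2c(C)c(Cl)c(OCc3ccccc3)c(C)c2OCc2ccccc2)cc1OCc1ccccc1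
F10 | step 2 | 4-chloro-2,5-dimethylbenzene-1,3-diol | Cc1cc(O)c(C)c(O)c1Cl
F11 | step 2 | N-[(3-chloro-4,6-dihydroxy-2,5-dimethylphenyl)methylidene]-N-methylmethanaminium chloride | C[N+](C)=Cc1c(C)c(Cl)c(O)c(C)c1O.[Cl-]
A1 | alternative 1 | methyl acetoacetate | COC(=O)CC(C)=O
A2 | alternative 1 | methyl (E)-but-2-enoate (methyl crotonate) | C/C=C/C(=O)OC
A3 | alternative 1 | methyl 6-methyl-2,4-dioxocyclohexane-1-carboxylate (racemic trans) | COC(=O)[C@@H]1[C@@H](C)CC(=O)CC1=O
A4 | alternative 1 | methyl 4-{[4,6-bis(benzyloxy)-3-chloro-2,5-dimethylbenzoyl]oxy}-6-methyl-2-oxocyclohex-3-ene-1-carboxylate (racemic trans) | COC(=O)[C@@H]1[C@@H](C)CC(OC(=O)c2c(C)c(Cl)c(OCc3ccccc3)c(C)c2OCc2ccccc2)=CC1=O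
A5 | alternative 2 | 3-hydroxy-4-(methoxycarbonyl)-5-methylphenyl (E)-5-chloro-2-diazo-4-methyl-3-oxopent-4-enoate | COC(=O)c1c(C)cc(OC(=O)C(=[N+]=[N-])C(=O)/C(C)=C/Cl)cc1O
A6 | alternative 2 | 1-(triisopropylsiloxy)propyne | CC#CO[Si](C(C)C)(C(C)C)C(C)C
A7 | alternative 2 | methyl 4-{[3-chloro-4-hydroxy-2,5-dimethyl-6-(triisopropylsilyloxy)benzoyl]oxy}-2-hydroxy-6-methylbenzoate | COC(=O)c1c(C)cc(OC(=O)c2c(C)c(Cl)c(O)c(C)c2O[Si](C(C)C)(C(C)C)C(C)C)cc1O
A8 | alternative 3 | 4-methoxy-4-(trimethylsilyloxy)buta-1,3-dien-2-yl 3-chloro-4,6-bis(methoxymethoxy)-2,5-dimethylbenzoate (ketene acetal geometry not defined) | C=C(OC(=O)c1c(C)c(Cl)c(OCOC)c(C)c1OCOC)C=C(OC)O[Si](C)(C)C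
A9 | alternative 3 | methyl but-2-ynoate | CC#CC(=O)OC
A10 | alternative 3 | methyl 4-{[3-chloro-4,6-bis(methoxymethoxy)-2,5-dimethylbenzoyl]oxy}-2-hydroxy-6-methylbenzoate | COC(=O)c1c(C)cc(OC(=O)c2c(C)c(Cl)c(OCOC)c(C)c2OCOC)cc1O
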